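In a closed, stirred vessel, Q takes one X to give D and E, a further X can sit on that D, and pairs of X leave as X2.

    Q + X → D + E (k1 = 0.0029 M⁻¹ s⁻¹)
    X + D ⇌ X.D, settled at all times (K2 = 18000 M⁻¹)
    2 X → X2 (k3 = 1.6 × 10⁻⁴ M⁻¹ s⁻¹)

Q 0.050 M; time 10 d

- two of one species on the left: rate k times its square, two consumed each time
- the amount of X is what is sought; it is there from the start
- run time (flask): 10 d

- the concentration of X at which the part of the Q that has reacted at 10 d is just 80%, in M

Two chemists dispute the charge of X, counted as a fraction of the charge of Q. The first says each Q reacted leaves a D that holds an X, so two X per Q reacted make 1.60. The second answers that D need not be full at the end, since a slow trickle of Q can still go on.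

My own reckoning sides with the second. In logarithms Q falls by k1 times free X times time, and free X is the odds over K2, the odds being X.D over empty D, with X.D as the resting state of X. So 0.139 is the ration, the logarithmic fall of Q that a whole run buys at odds of one. Q first meets X on a time of 0.0798 d, far shorter than the run, so I reckon with a quick stretch that I count as ending with D full. Trying a charge of 1.33, I put the end of that stretch at 0.665 of Q used. The fall to 20.0% of Q left then costs 0.511, which needs mean odds of 3.68 against end odds of 2.00. Odds falling from high values to that end can give such a mean, so I hold to about 1.33, with X2 uncounted.

The forecast, the second chemist's number, is 0.067 M, between 0.062 M and 0.073 M, and it “puts the X.D site about two-thirds filled at 10 d”.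

The flask needs a charge of X of 0.0702 M, or 1.40 as a fraction, which is less than the first chemist's count. That count comes close in this flask early: at 1.00 d, with 0.647% of the charged X free, the odds are 8.18, so D is 89.1% filled. From the 70.1% of Q used then to 80%, the ration asks mean odds of 3.21. The ration of 0.139 is built from k1, K2 and the run, with no charge in it, and the flask at twice the dilution, under that same ration, reaches 79.6%.

The rate constants stand for no real mixture; the result is computed.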